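**Assumption:** Both stereocentres of α-bisabolol are destroyed in Step 1, so racemic or natural (−)-α-bisabolol work equally. The catalyst antipode in Step 2 is chosen to give the (2R,6S) spiro-bromide.

**Retrosynthesis**
- Obtusane ⇒ tertiary bromide from the trans-chlorohydrin 4, formed with retention through chloronium participation (Markovnikov chlorohydrin of the ring-B alkene of 3).
- 3 (bromo-β-chamigrene type) ⇒ ring A and the spiro centre from a bromonium-induced cation–olefin spirocyclization of (E)-γ-bisabolene (2). The ring-B alkene already present in 2 becomes the later halogenation site.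
- 2 ⇒ dehydration of commercial α-bisabolol (1), which already contains ring B and the prenyl chain.
- Ring order: ring B is pre-formed, ring A is closed in Step 2, and the ring-B halogens are added last.

**Step 1**
Reactants: 1, α-bisabolol (6-methyl-2-(4-methylcyclohex-3-en-1-yl)hept-5-en-2-ol)
Product: 2, (E)-γ-bisabolene
Conditions: Martin sulfurane, CH2Cl2, 0 °C to rt; AgNO3–silica chromatography to isolate the E isomer
Reagents that add atoms: none
Why: Dehydration of the tertiary alcohol toward the ring methine gives the tetrasubstituted exocyclic alkene (Zaitsev-type dehydration), which is needed as the nucleophile in Step 2. It erases both stereocentres of 1, and the E isomer, in which the ring CH2 next to the ring C=CH side is trans to the chain, is separated from Z and the other regioisomers.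

**Step 2**
Reactants: 2
Product: 3, (2R,6S)-2-bromo-1,1,9-trimethyl-5-methylidenespiro[5.5]undec-8-ene
Conditions: NBS (1.1 equiv), chiral BINOL-derived phosphoramidite/thiophosphoramide Lewis-base catalyst (10 mol %), CH2Cl2, –78 to –40 °C
Reagents that add atoms: N-bromosuccinimide, O=C1CCC(=O)N1Br
Why: This is a bromonium-induced polyene spirocyclization. Bromonium formation is reversible, and only the prenyl bromonium is captured by the tetrasubstituted alkene. Anti attack in a chair transition state puts Br equatorial on the new CHBr carbon. The E geometry (allylic ring arm pseudo-equatorial, the other ring arm axial) fixes the spiro centre relative to C–Br. Loss of H+ from the C7 cation gives the exocyclic methylene. The chiral catalyst sets the absolute configuration.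

**Step 3**
Reactants: 3
Product: 4, (2R,6S,8S,9S)-2-bromo-8-chloro-1,1,9-trimethyl-5-methylidenespiro[5.5]undecan-9-ol
Conditions: NCS (1.05 equiv), acetone/H2O 4:1, 0 °C, 30 min
Reagents that add atoms: N-chlorosuccinimide, O=C1CCC(=O)N1Cl; water, O
Why: Chlorohydrin formation (Markovnikov) puts Cl+ on the less substituted C5 and water anti on the tertiary C4, and the trisubstituted ring alkene reacts in preference to the hindered 1,1-disubstituted methylene. The chloronium is expected to form on the face anti to the axial C(=CH2) bridge (syn to CMe2), which sets Cl up and OH down. This face selectivity is substrate-controlled and is the main uncertainty; a diastereomer mixture is likely and the desired isomer is separated.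

**Step 4**
Reactants: 4
Product: 5, obtusane
Conditions: 48% aq. HBr (2 equiv), CH2Cl2, 0 °C, 10 min
Reagents that add atoms: hydrogen bromide, Br
Why: The tertiary alcohol ionizes with anchimeric assistance from the anti-disposed C5 chlorine, and bromide reopens the chloronium at the tertiary carbon. This gives net retention, with Br anti to Cl, and the Cl stereocentre is untouched. Kinetic tertiary-alcohol ionization is expected to outrun hydrobromination of the hindered exocyclic methylene.

**Checks performed**
- The SMILES of 5 is identical to the target SMILES.
- Atom balance, Step 1: C15H26O − H2O = C15H24.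
- Atom balance, Step 2: C15H24 + Br+ − H+ = C15H23Br.
- Atom balance, Step 3: C15H23Br + HOCl = C15H24BrClO.
- Atom balance, Step 4: C15H24BrClO + HBr − H2O = C15H23Br2Cl.
- Stereocentres set: CHBr and spiro in Step 2; CHCl and C(Me)Br in Steps 3 and 4. None is disturbed afterwards.
- Functional-group survival: the ring-A secondary bromide and the exocyclic methylene survive Steps 3 and 4.

**Compound list**
1 | α-bisabolol (stereocentres irrelevant) | CC1=CCC(CC1)C(C)(O)CCC=C(C)C | starting material
2 | (E)-γ-bisabolene | CC(C)=CCC/C(C)=C1/CC=C(C)CC1 | intermediate
3 | (2R,6S)-2-bromo-1,1,9-trimethyl-5-methylidenespiro[5.5]undec-8-ene | C=C1CC[C@@H](Br)C(C)(C)[C@]12CCC(C)=CC2 | intermediate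
4 | (2R,6S,8S,9S)-2-bromo-8-chloro-1,1,9-trimethyl-5-methylidenespiro[5.5]undecan-9-ol | C=C1CC[C@@H](Br)C(C)(C)[C@]12CC[C@](C)(O)[C@@H](Cl)C2 | intermediate
5 | obtusane, (2R,6S,8S,9S)-2,9-dibromo-8-chloro-1,1,9-trimethyl-5-methylidenespiro[5.5]undecane | C=C1CC[C@@H](Br)C(C)(C)[C@]12CC[C@](C)(Br)[C@@H](Cl)C2 | target

**Totals:** 4 steps; longest linear sequence 4.

**Three steps most likely to fail**
1. **Step 2 (enantioselective spirocyclization):** A chiral bromonium catalyst for this substrate is unprecedented, and the competing ring-B alkene and endocyclic elimination could lower yield and ee. Fallback: run the racemic cyclization with BDSB (Et2SBr·SbCl5Br), then resolve 3 by preparative chiral SFC/HPLC.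
2. **Step 1 (dehydration):** Regio- and E/Z-selectivity are poor, and acid can cyclize the prenyl alkene. Fallback: build 2 by McMurry cross-coupling of 4-methylcyclohex-3-en-1-one with sulcatone, so the tetrasubstituted alkene is formed directly.
3. **Step 3 (ring-B diastereoselectivity):** The face selectivity of the chloronium may be low or reversed. Fallback: Shi asymmetric epoxidation of 3 (catalyst-controlled face), then SN2-type opening of the epoxide at the secondary carbon with chloride, then Step 4.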